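# Stypandrol by (2+2+2) cycloaddition of three alkynes – full route proposal

**Numbering used throughout.** 1 hex-5-ynoic acid; 2 hex-5-ynoyl imidazole; 3 N-methoxy-N-methylhex-5-ynamide; 4 ethoxyethyne; 5 lithium ethoxyacetylide; 6 lithium hemiaminal adduct; 7 1-ethoxyocta-1,7-diyn-3-one; 8 pent-3-yn-2-one; 9 7-acetyl-8-ethoxy-6-methyl-3,4-dihydronaphthalen-1(2H)-one; 10 its 4H-naphthalen-1-one dehydro form; 11 1-(1-ethoxy-8-hydroxy-3-methylnaphthalen-2-yl)ethan-1-one; 12 its 7-bromide; 13 its 7-pinacolboronate; 14 the bis-ethyl ether of the target; 15 stypandrol.

Atom labels C1–C8a refer to each naphthalene half of the target: C1–OH, C2–acetyl, C3–methyl, C4–H, C4a, C5–H, C6–H, C7–aryl, C8–OH, C8a. Ring A is C1–C4/C4a/C8a and ring B is C4a/C5–C8/C8a.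

Remark on the chemistry: the biaryl axis has only the two C8 hydroxyl groups as ortho substituents and is taken as freely rotating, so no axial configuration is controlled; racemic BINAP is therefore sufficient in the key step.

## Analysis of the target

Stypandrol is a symmetrical dimer: two identical 2-acetyl-1,8-dihydroxy-3-methylnaphthalene halves joined by one biaryl bond between C7 and C7'. It has no stereocentre, and the biaryl axis is not hindered enough to be configurationally stable, so the problem is one of constitution only. The peri-dihydroxynaphthalene units are electron-rich and easily oxidised to quinones, and each C1 hydroxyl is chelated to the neighbouring acetyl group, so at least one oxygen per half is best kept masked until the end. Two things make the synthesis hard. Ring A carries a different group at every one of its six positions, with oxygen, acetyl and methyl on three adjacent carbons. The biaryl bond must also be made at C7, ortho to the C8 hydroxyl, while C5, para to that hydroxyl, is unsubstituted. The strategy rests on ring A: cutting C1–C2, C3–C4 and C4a–C8a divides it into a two-carbon piece C2–C3 that carries acetyl and methyl, and two two-carbon pieces C1/C8a and C4a/C4. The three pieces are three alkynes, and the four-atom tether C5–C6–C7–C8 between the latter two becomes ring B with C8 as a carbonyl group. That carbonyl later becomes the C8 hydroxyl, which in turn marks the neighbouring C7 for the biaryl bond.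

## Retrosynthetic reasoning

**15 to 14.** The two O–ethyl bonds on the C1 oxygens are cut last. The ether keeps each half less oxidisable during the coupling steps, and it is the form in which the C1 oxygen enters the synthesis. The forward reaction is a Lewis-acid dealkylation that must cleave two ethyl aryl ethers, each flanked by an acetyl carbonyl and a peri hydroxyl, without touching the ketones.

**14 to 12 (through 13).** The C7–C7' bond is cut because it joins two identical halves, so one monomer made once serves twice. A direct oxidative phenol coupling of a monomeric half was not relied on for this bond. With C5 unsubstituted, para–para and ortho–para coupling are expected to compete with the ortho–ortho mode that the target needs. A homocoupling of the aryl bromide 12 fixes the position of the bond by the position of the halogen. In the forward direction half of 12 is turned into the boronate 13 in the flask, and 13 couples with the rest of 12.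

**12 to 11.** The C7–Br bond is cut. The free C8 hydroxyl of 11 activates C7 (ortho) and C5 (para); the forward reaction is an amine-catalysed ortho-bromination, which delivers the halogen through the phenol oxygen. Ring A is deactivated by the acetyl group and should not compete.

**11 to 9 (through 10).** Two hydrogens are added back to ring B, turning the C8 naphthol into a ketone. This is the point at which the target's second aromatic ring is traded for a tetralone that a cycloaddition can deliver. The forward reaction is a dehydrogenation that must act on the ring ketone only. A palladium-catalysed aerobic dehydrogenation meets this need by mechanism, because the acetyl group has no β-hydrogen. An iodine-based oxidant was avoided, since such reagents oxidise the product naphthol on to an ortho-quinone.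

**9 to 7 and 8.** Three bonds of ring A are cut at once: C1–C2, C3–C4 and C4a–C8a. This is preferred over any stepwise benzannulation because it removes both carbocycles in one operation and gives two small acyclic pieces, 7 and 8, that already hold every substituent of ring A at the correct oxidation level. The forward reaction is a metal-catalysed (2+2+2) cycloaddition that has to pair the diyne with the monoalkyne rather than with itself, and has to place the acetyl carbon of 8 next to the ethoxy-bearing carbon.

**7 to 3 and 4 (through 5 and 6).** The C8–C8a bond between the carbonyl carbon and the alkyne is cut, giving an acyl donor and an acetylide. The Weinreb amide 3 is chosen as acyl donor because its chelated adduct 6 stops at the ketone stage. Ethoxyethyne 4 brings in the C1 oxygen already protected.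

**3 to 1 (through 2).** The amide C–N bond is cut back to the commercial acid 1, which supplies C4, C4a, C5, C6, C7 and C8.

## Alternatives that were turned down

**Alternative 1: both acylated rings A by a double anhydride–alkyne annulation.**
- Disconnection: C1–C2 and C3–C4 in each half, with the biaryl bond already present in the bis(homophthalic anhydride) A1.
- Forward key step: A1 is deprotonated twice at its benzylic carbons and adds to two molecules of 8 (Tamura cycloaddition). Each half closes ring A and loses CO2, giving the 8,8'-di-O-methyl ether A2, one demethylation away from the target.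
- For it: the orientation of 8 is set by the polarity of a conjugate addition followed by acylation, and no late halogenation or biaryl coupling is needed. On both points it is stronger than the chosen route.
- Against it: A1 is a biphenyl in which each ring carries four adjacent substituents (aryl, methoxy, carboxyl, carboxymethyl). It has to be assembled in many steps, including a biaryl coupling of its own, so the difficulty is moved rather than removed. The weakly nucleophilic anhydride anion must also add twice to a β-methyl-substituted ynone, and the mono-adduct is a poorly soluble salt.
- Comparison: the chosen strategy reaches its key step in two steps from acyclic commercial materials and runs it under neutral conditions. It pays for this with a less secure orientation of 8 and three extra steps after the key step.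

**Alternative 2: a bitetralone from a diene diester, aromatised late.**
- Disconnection: C5–C6 and C7–C8 in both halves.
- Forward key step: two equivalents of the laterally lithiated symmetrical isophthalate A3 add to the two methylene ends of the diene diester A4. Each resulting ester enolate closes onto the neighbouring aryl ester, giving the bitetralone A5 as a mixture of diastereomers.
- For it: the C7–C7' bond comes from a cheap C6 building block, the regiochemistry of the biaryl bond is beyond doubt, and the symmetry of A3 removes any question of which methyl group reacts. In the certainty of the biaryl position it is stronger than the chosen route.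
- Against it: A4 polymerises and dimerises readily. The first conjugate addition gives an extended enolate that can react at its far end. Two adjacent quaternary carbons must be formed. After the key step both β-keto esters must be decarboxylated, both rings B dehydrogenated, both hindered aryl esters converted into acetyl groups, and both ethers cleaved.
- Comparison: the chosen route delivers ring A with the acetyl group in place and the correct oxidation level, so its endgame is shorter.

**Alternative 3: ring B by cyclisation of a lateral-methyl enaminone.**
- Disconnection: C5–C6.
- Forward key step: the mono-enaminone A6 is deprotonated at its C4a methyl group. The resulting ortho-quinodimethane enolate closes onto the enaminone carbon and loses dimethylamine, giving the naphthol A7.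
- For it: ring A comes from a cheap symmetrical aromatic feedstock, no transition metal is needed, and the ring closure has only one possible regiochemistry. On cost and on the certainty of the substitution pattern of ring A it is as strong as or stronger than the chosen route.
- Against it: two equivalent, hindered acetyl groups must be differentiated by a mono-condensation. The base step has to deprotonate a benzylic methyl group in the presence of a more acidic acetyl group and a second, unproductive ortho methyl group. A7 is the O-methyl counterpart of 11, so the same bromination, homocoupling and dealkylation would still follow.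
- Comparison: the step count to the naphthol is similar. The chosen route avoids the differentiation of twin groups and the strong-base step, and forms both rings in one catalytic, atom-economical operation.

Key step: step 3

## Route

Step 1
Reactants: 1 hex-5-ynoic acid
Product: 3 N-methoxy-N-methylhex-5-ynamide, via hex-5-ynoyl imidazole 2 (not isolated)
Conditions: CDI, CH2Cl2, rt; then MeNHOMe·HCl, rt
Reagents that add atoms: N,O-dimethylhydroxylamine hydrochloride, CNOC.Cl
Why: Standard Weinreb amide formation through the acyl imidazole; the terminal alkyne is inert and the imidazole set free takes up the hydrogen chloride of the amine salt.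

Step 2
Reactants: 3 N-methoxy-N-methylhex-5-ynamide; 4 ethoxyethyne
Product: 7 1-ethoxyocta-1,7-diyn-3-one, via lithium ethoxyacetylide 5 (not isolated), via lithium hemiaminal adduct 6 (not isolated)
Conditions: 4 (1.4 equiv), n-BuLi, THF, −78 °C; then 3, −78 → −20 °C; inverse quench into cold aq. NaHSO4/Et2O, then NaHCO3 wash
Reagents that add atoms: none
Why: Acylation of a lithium acetylide by a Weinreb amide; the lithium chelate 6 holds the tetrahedral adduct until the quench, so no second addition occurs, and proton exchange with the terminal alkyne of 3 is slow at −78 °C and at worst consumes some of the excess of 5. The cold acidic inverse quench keeps the liberated hydroxylamine protonated so that it cannot add to the push–pull ynone, and the short contact time limits hydration of the ethoxyalkyne.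

Step 3
Reactants: 7 1-ethoxyocta-1,7-diyn-3-one; 8 pent-3-yn-2-one
Product: 9 7-acetyl-8-ethoxy-6-methyl-3,4-dihydronaphthalen-1(2H)-one
Conditions: [Rh(cod)2]BF4 (5 mol %), rac-BINAP (5 mol %), H2 then Ar, CH2Cl2, rt; 7 added over 4 h to 8 (3 equiv)
Reagents that add atoms: none
Why: Cationic rhodium/bisphosphine-catalysed (2+2+2) cross-cyclotrimerisation of a tethered 1,7-diyne with a monoalkyne, the known route to tetralins and fused aryl ketones, here applied to an ethoxy ynone diyne and an ynone. The monovalent rhodium–BINAP cation, freed of cod by hydrogenation, binds both triple bonds of 7 and couples their inner carbons oxidatively, which forms C4a–C8a and closes ring B as a six-membered carbocycle fused to a catalyst-bound metallacyclopentadiene of trivalent rhodium. Alkyne 8 then inserts into the less hindered Rh–C bond at the CH terminus (C4) with its methyl-bearing β-carbon forming C3–C4, the polarity of a conjugate carbometalation, so that the acetyl-bearing carbon stays on rhodium. Reductive elimination joins this carbon to the ethoxy-bearing carbon (C1–C2), closes ring A directly as a benzene ring and returns monovalent rhodium. No stereocentre is formed. The step needs cross- over homo-cyclotrimerisation, which slow addition of 7 to an excess of the slowly self-trimerising internal ynone 8 should secure. It also needs one orientation of 8, which is favoured both by the smaller methyl end meeting the unhindered C4 terminus in the C–C bond-forming insertion and by the electrophilic β-carbon of the ynone. The neutral medium at room temperature spares the acid- and heat-sensitive ethoxyalkyne and both ketones.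

Step 4
Reactants: 9 7-acetyl-8-ethoxy-6-methyl-3,4-dihydronaphthalen-1(2H)-one
Product: 11 1-(1-ethoxy-8-hydroxy-3-methylnaphthalen-2-yl)ethan-1-one, via 7-acetyl-8-ethoxy-6-methylnaphthalen-1(4H)-one 10 (not isolated)
Conditions: Pd(OCOCF3)2 (5 mol %), 2-(dimethylamino)pyridine (10 mol %), TsOH·H2O (20 mol %), O2 (1 atm), DMSO, 80 °C
Reagents that add atoms: none
Why: Palladium-catalysed aerobic dehydrogenation of a cyclic ketone: α-palladation of the ring ketone and β-hydride elimination give the enone 10, which tautomerises to the naphthol. The acetyl group has no β-hydrogen and cannot react in this way, so the two ketones are distinguished by mechanism.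

Step 5
Reactants: 11 1-(1-ethoxy-8-hydroxy-3-methylnaphthalen-2-yl)ethan-1-one
Product: 12 1-(7-bromo-1-ethoxy-8-hydroxy-3-methylnaphthalen-2-yl)ethan-1-one
Conditions: NBS (1.0 equiv), i-Pr2NH (10 mol %), CH2Cl2, 0 °C
Reagents that add atoms: N-bromosuccinimide, O=C1CCC(=O)N1Br
Why: Secondary-amine-catalysed ortho-bromination of a naphthol: the N-bromoamine formed in the flask is held at the phenolic oxygen and delivers bromine to the ortho carbon C7 rather than to the para carbon C5. Ring A is deactivated by the acetyl group, and the ketone does not enolise under these conditions.

Step 6
Reactants: 12 1-(7-bromo-1-ethoxy-8-hydroxy-3-methylnaphthalen-2-yl)ethan-1-one (two molecules)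
Product: 14 1,1'-(8,8'-diethoxy-1,1'-dihydroxy-6,6'-dimethyl-[2,2'-binaphthalene]-7,7'-diyl)di(ethan-1-one), via aryl pinacolboronate 13 (not isolated)
Conditions: B2pin2 (0.55 equiv), PdCl2(dppf) (5 mol %), KOAc, 1,4-dioxane, 90 °C; then aq. K3PO4, 90 °C
Reagents that add atoms: none
Why: One-pot Miyaura borylation and Suzuki–Miyaura coupling: about half of 12 is converted by zerovalent palladium and the diboron into 13, which couples with the remaining 12 once aqueous phosphate is added. The new biaryl bond has only the two hydroxyl groups as ortho substituents, and free ortho-halophenols and aryl ketones are tolerated by these weak bases.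

Step 7
Reactants: 14 1,1'-(8,8'-diethoxy-1,1'-dihydroxy-6,6'-dimethyl-[2,2'-binaphthalene]-7,7'-diyl)di(ethan-1-one)
Product: 15 stypandrol, 1,1'-(1,1',8,8'-tetrahydroxy-6,6'-dimethyl-[2,2'-binaphthalene]-7,7'-diyl)di(ethan-1-one)
Conditions: BCl3 (6 equiv), CH2Cl2, −78 → 0 °C; then H2O
Reagents that add atoms: none
Why: Lewis-acid cleavage of aryl alkyl ethers: each ethoxy oxygen lies between the acetyl carbonyl and the peri hydroxyl, so boron is chelated there and chloride attacks the ethyl group. The aryl ketones and the biaryl bond are unaffected, and the oxidisable tetrol is released only in the last step.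

## Compound list

1 | hex-5-ynoic acid | C#CCCCC(=O)O | starting material
2 | 1-(1H-imidazol-1-yl)hex-5-yn-1-one (hex-5-ynoyl imidazole) | C#CCCCC(=O)n1ccnc1 | intermediate
3 | N-methoxy-N-methylhex-5-ynamide | C#CCCCC(=O)N(C)OC | intermediate
4 | ethoxyethyne | CCOC#C | starting material
5 | lithium ethoxyacetylide | [Li]C#COCC | intermediate
6 | lithium 1-ethoxy-3-[methoxy(methyl)amino]octa-1,7-diyn-3-olate (racemic) | [Li+].CCOC#CC([O-])(CCCC#C)N(C)OC | intermediate
7 | 1-ethoxyocta-1,7-diyn-3-one | CCOC#CC(=O)CCCC#C | intermediate
8 | pent-3-yn-2-one | CC#CC(C)=O | starting material
9 | 7-acetyl-8-ethoxy-6-methyl-3,4-dihydronaphthalen-1(2H)-one | CCOc1c(C(C)=O)c(C)cc2c1C(=O)CCC2 | intermediate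
10 | 7-acetyl-8-ethoxy-6-methylnaphthalen-1(4H)-one | CCOc1c(C(C)=O)c(C)cc2c1C(=O)C=CC2 | intermediate
11 | 1-(1-ethoxy-8-hydroxy-3-methylnaphthalen-2-yl)ethan-1-one | CCOc1c(C(C)=O)c(C)cc2cccc(O)c12 | intermediate
12 | 1-(7-bromo-1-ethoxy-8-hydroxy-3-methylnaphthalen-2-yl)ethan-1-one | CCOc1c(C(C)=O)c(C)cc2ccc(Br)c(O)c12 | intermediate
13 | 1-[1-ethoxy-8-hydroxy-3-methyl-7-(4,4,5,5-tetramethyl-1,3,2-dioxaborolan-2-yl)naphthalen-2-yl]ethan-1-one | CCOc1c(C(C)=O)c(C)cc2ccc(B3OC(C)(C)C(C)(C)O3)c(O)c12 | intermediate
14 | 1,1'-(8,8'-diethoxy-1,1'-dihydroxy-6,6'-dimethyl-[2,2'-binaphthalene]-7,7'-diyl)di(ethan-1-one) | CCOc1c(C(C)=O)c(C)cc2ccc(-c3ccc4cc(C)c(C(C)=O)c(OCC)c4c3O)c(O)c12 | intermediate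
15 | stypandrol, 1,1'-(1,1',8,8'-tetrahydroxy-6,6'-dimethyl-[2,2'-binaphthalene]-7,7'-diyl)di(ethan-1-one) | CC(=O)c1c(C)cc2ccc(-c3ccc4cc(C)c(C(C)=O)c(O)c4c3O)c(O)c2c1O | target

## Step count and the least certain steps

Total: 7 steps. Longest linear sequence: 7 steps (1 → 3 → 7 → 9 → 11 → 12 → 14 → 15); 4 and 8 enter as commercial reagents.

**Step 3 (key step).**
- What may go wrong: insertion of 8 in the reverse orientation would place the acetyl group next to C4. The oxidative coupling of a 1,7-diyne without substituents on its tether is slow, so oligomerisation of 7, or a trimer of its terminal alkyne with two molecules of 8, may win. The cationic metal may also degrade the push–pull ethoxy ynone.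
- Fallback: the three-component union is replaced by a cycloaddition whose regiochemistry is fixed by connectivity. It sets out from 7 and 8 and returns at 9.
  - Hydroiodination of 8 (NaI, AcOH) and acid equilibration give (E)-4-iodopent-3-en-2-one F1.
  - Sonogashira coupling of F1 with the terminal alkyne of 7 (PdCl2(PPh3)2, CuI, Et3N, THF, rt) gives (E)-12-ethoxy-4-methyldodec-3-ene-5,11-diyne-2,10-dione F2. A tertiary amine is used so that it does not add to the ynone.
  - Heating F2 in toluene brings about an intramolecular [4+2] cycloaddition of the conjugated enyne with the ynone triple bond. This forms C4a–C8a and C1–C2, and the resulting cyclic allene aromatises by hydrogen shift from C2 to C4 to give 9.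

**Step 2.**
- What may go wrong: addition of the liberated N,O-dimethylhydroxylamine to the ynone during the quench, acid-promoted hydration of the ethoxyalkyne to a β-keto ester, or self-condensation after proton exchange at the terminal alkyne.
- Fallback: the ketone is reached by alcohol oxidation instead of acyl substitution. It sets out from 3 and returns at 7.
  - Reduction of 3 (i-Bu2AlH, THF, −78 °C) gives hex-5-ynal F3.
  - Addition of 5 at −78 °C, which is fast for an aldehyde and liberates no amine, gives racemic 1-ethoxyocta-1,7-diyn-3-ol F4.
  - Oxidation of F4 with MnO2 in CH2Cl2 under neutral conditions gives 7.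

**Step 4.**
- What may go wrong: further oxidation of the electron-rich naphthol under oxygen, or slow α-palladation next to the peri ethoxy group.
- Fallback: the dehydrogenation is replaced by a halogenation–elimination sequence. It sets out from 9 and returns at 12, so step 5 is skipped.
  - Double α-bromination of the ring ketone (CuBr2, EtOAc/CHCl3, reflux) gives 7-acetyl-2,2-dibromo-8-ethoxy-6-methyl-3,4-dihydronaphthalen-1(2H)-one F5. The ring ketone enolises faster than the twisted, doubly ortho-substituted acetyl group.
  - Elimination of hydrogen bromide (DBU, MeCN) and tautomerisation give 12, with the bromine placed at C7 by the position of the former ketone.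

**Step 5.**
- What may go wrong: competing attack at C5, para to the hydroxyl, or double bromination.
- Fallback: the electrophilic substitution is replaced by a tether-directed C–H borylation. It sets out from 11 and returns at 13, which is then dimerised to 14.
  - Dehydrogenative silylation of the hydroxyl (Et2SiH2, [Ir(cod)Cl]2 cat., THF) gives 1-{8-[(diethylsilyl)oxy]-1-ethoxy-3-methylnaphthalen-2-yl}ethan-1-one F6.
  - Iridium-catalysed borylation directed by the Si–H group ([Ir(cod)Cl]2, 4,4'-di-tert-butyl-2,2'-bipyridine, B2pin2, THF, 80 °C) can reach only C7 and gives the borylated silyl ether F7.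
  - Hydrolytic work-up removes the silyl group and gives 13.
  - Oxidative homocoupling of 13 (Pd(OAc)2 cat., O2, aq. K2CO3, DMF) gives 14.

**Step 6.**
- What may go wrong: protodeborylation of 13 or hydrodebromination of 12 before the cross-coupling, and slowing of the catalyst by the chelating naphtholate.
- Fallback: a reductive homocoupling on the protected phenol. It sets out from 12 and returns at 15.
  - Protection (MOMCl, i-Pr2NEt, CH2Cl2) gives 1-[7-bromo-1-ethoxy-8-(methoxymethoxy)-3-methylnaphthalen-2-yl]ethan-1-one F8.
  - Homocoupling mediated by zerovalent nickel (Ni(cod)2, 2,2'-bipyridine, DMF, 60 °C) gives the bis(methoxymethyl) ether of 14, F9.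
  - BCl3 in CH2Cl2 removes the methoxymethyl and ethyl groups together and gives 15.

## Further compounds

F1 | step 3 | (E)-4-iodopent-3-en-2-one | CC(=O)/C=C(\C)I
F2 | step 3 | (E)-12-ethoxy-4-methyldodec-3-ene-5,11-diyne-2,10-dione | CC(=O)/C=C(\C)C#CCCCC(=O)C#COCC
F3 | step 2 | hex-5-ynal | C#CCCCC=O
F4 | step 2 | 1-ethoxyocta-1,7-diyn-3-ol (racemic) | CCOC#CC(O)CCCC#C
F5 | step 4 | 7-acetyl-2,2-dibromo-8-ethoxy-6-methyl-3,4-dihydronaphthalen-1(2H)-one | CCOc1c(C(C)=O)c(C)cc2c1C(=O)C(Br)(Br)CC2
F6 | step 5 | 1-{8-[(diethylsilyl)oxy]-1-ethoxy-3-methylnaphthalen-2-yl}ethan-1-one | CCOc1c(C(C)=O)c(C)cc2cccc(O[SiH](CC)CC)c12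
F7 | step 5 | 1-{8-[(diethylsilyl)oxy]-1-ethoxy-3-methyl-7-(4,4,5,5-tetramethyl-1,3,2-dioxaborolan-2-yl)naphthalen-2-yl}ethan-1-one | CCOc1c(C(C)=O)c(C)cc2ccc(B3OC(C)(C)C(C)(C)O3)c(O[SiH](CC)CC)c12
F8 | step 6 | 1-[7-bromo-1-ethoxy-8-(methoxymethoxy)-3-methylnaphthalen-2-yl]ethan-1-one | CCOc1c(C(C)=O)c(C)cc2ccc(Br)c(OCOC)c12
F9 | step 6 | 1,1'-[8,8'-diethoxy-1,1'-bis(methoxymethoxy)-6,6'-dimethyl-[2,2'-binaphthalene]-7,7'-diyl]di(ethan-1-one) | CCOc1c(C(C)=O)c(C)cc2ccc(-c3ccc4cc(C)c(C(C)=O)c(OCC)c4c3OCOC)c(OCOC)c12
A1 | alternative 1 | 8,8'-dimethoxy-[7,7'-biisochromane]-1,1',3,3'-tetrone | COc1c(-c2ccc3c(c2OC)C(=O)OC(=O)C3)ccc2c1C(=O)OC(=O)C2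
A2 | alternative 1 | 8,8'-di-O-methylstypandrol | CC(=O)c1c(C)cc2ccc(-c3ccc4cc(C)c(C(C)=O)c(O)c4c3OC)c(OC)c2c1O
A3 | alternative 2 | dimethyl 2-methoxy-4,6-dimethylbenzene-1,3-dicarboxylate | COC(=O)c1c(C)cc(C)c(C(=O)OC)c1OC
A4 | alternative 2 | dimethyl 2,3-dimethylidenebutanedioate | C=C(C(=O)OC)C(=C)C(=O)OC
A5 | alternative 2 | tetramethyl 8,8'-dimethoxy-6,6'-dimethyl-1,1'-dioxo-3,3',4,4'-tetrahydro-[2,2'-binaphthalene]-2,2',7,7'-tetracarboxylate (mixture of diastereomers) | COC(=O)c1c(C)cc2c(c1OC)C(=O)C(C(=O)OC)(CC2)C1(C(=O)OC)CCc2cc(C)c(C(=O)OC)c(OC)c2C1=O
A6 | alternative 3 | (E)-1-(3-acetyl-2-methoxy-4,6-dimethylphenyl)-3-(dimethylamino)prop-2-en-1-one | CC(=O)c1c(C)cc(C)c(C(=O)/C=C/N(C)C)c1OC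
A7 | alternative 3 | 1-(8-hydroxy-1-methoxy-3-methylnaphthalen-2-yl)ethan-1-one | CC(=O)c1c(C)cc2cccc(O)c2c1OC
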